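**Strategy**

- Retrosynthesis: the C3'–Br and C4'–Cl bonds of ring B are traced back, by a positional interchange of the two halogens, to the isomer with Br on C4' and Cl on C3', and from there to the C3'=C4' alkene. Ring A is then cut at O1–C6 and C5–Br (bromoetherification), the chain at C5=C6 (cross-metathesis) and at C3–C4 (allylation), which leaves (R)-limonene oxidised at its isopropenyl methyl group.
- Forward order: ring B is bought in limonene. The chain is grown on the isopropenyl group (hydroxylation, epoxidation, reduction, oxidation, allylation, prenyl formation). Ring A closes by 6-endo bromoetherification. The ring B halogens go in last (chlorohydrin, tertiary bromide, interchange).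
- Enabling feature: in ring B (cyclohexane C1'–C6', C1' bonded to C2 of the oxane) the secondary C3'–Br and the tertiary C4'–Cl (C4' also bears the methyl) are trans-diequatorial, with Br cis to the C1' substituent. Diaxial Markovnikov addition to the C3'=C4' alkene cannot give this array, but it is the exact dyotropic partner of the accessible trans-diaxial C4'–Br/C3'–Cl isomer, in which the equatorial oxane at C1' locks the two C–halogen bonds antiperiplanar.
- Stereochemistry: C1' comes from (R)-limonene, C2 from a reagent-controlled Sharpless epoxidation, C3 from chelation-controlled allylation, and C5 from the chair of the bromoetherification. C3' and C4' come from a diaxial chlorohydrin, a retentive bromination and the double inversion of the key step.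

Key step: step 11

Numbering used below: ring A is the oxane (O1, C2 to C6) and ring B the cyclohexane (C1' to C6'). Open-chain precursors carry the numbers their atoms will have in ring A.
Remark on the chemistry: the allyllithium, allylboronate and allylindium intermediates are aggregates or mixtures in solution, and each is drawn as its simplest monomeric formula.

Step 1
Reactants: 1 (R)-(+)-limonene
Product: 4 (R)-limonen-10-ol [2-[(1R)-4-methylcyclohex-3-en-1-yl]prop-2-en-1-ol], via 10-lithiolimonene 2 (not isolated), via dimethyl allylboronate 3 (not isolated)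
Conditions: n-BuLi, TMEDA, hexane, 0 °C to rt; B(OMe)3, Et2O, −78 °C to rt; H2O2, aq NaOH, 0 °C
Reagents that add atoms: n-butyllithium CCCC[Li] (Li of 2); trimethyl borate COB(OC)OC (B(OMe)2 of 3); hydrogen peroxide OO (hydroxyl O of 4)
Why: Allylic metalation, borylation and oxidative C–B to C–O conversion: n-BuLi·TMEDA should deprotonate the isopropenyl methyl group to a 2-substituted allyllithium, the allylboronate (degenerate toward 1,3-boron shift) is oxidised with 1,2-migration to oxygen, and the ring stereocentre is not involved.

Step 2
Reactants: 4 (R)-limonen-10-ol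
Product: 5 [(2S)-2-[(1R)-4-methylcyclohex-3-en-1-yl]oxiran-2-yl]methanol
Conditions: Ti(OiPr)4 (cat.), L-(+)-diethyl tartrate (cat.), t-BuOOH, 4 Å molecular sieves, CH2Cl2, −20 °C
Reagents that add atoms: tert-butyl hydroperoxide CC(C)(C)OO
Why: Sharpless asymmetric epoxidation is hydroxyl-directed, so only the allylic 1,1-disubstituted alkene should react while the ring alkene is spared, and the L-(+)-tartrate complex delivers oxygen to the face that gives the S oxirane carbon (the sense in which 2-methylallyl alcohol gives (S)-2-methylglycidol), under reagent control over the remote ring stereocentre.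

Step 3
Reactants: 5 [(2S)-2-[(1R)-4-methylcyclohex-3-en-1-yl]oxiran-2-yl]methanol
Product: 6 (2S)-2-[(1R)-4-methylcyclohex-3-en-1-yl]propane-1,2-diol
Conditions: LiAlH4, THF, 0 °C to rt; then Na2SO4·10H2O
Reagents that add atoms: none
Why: Reductive epoxide opening by SN2 attack of hydride at the unsubstituted CH2 terminus should give the methyl group and the tertiary alcohol, and the C–O bond at the quaternary carbon is not broken, so its S configuration is kept.

Step 4
Reactants: 6 (2S)-2-[(1R)-4-methylcyclohex-3-en-1-yl]propane-1,2-diol
Product: 7 (2S)-2-hydroxy-2-[(1R)-4-methylcyclohex-3-en-1-yl]propanal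
Conditions: SO3·pyridine, DMSO, Et3N, CH2Cl2, 0 °C; used crude
Reagents that add atoms: none
Why: Parikh–Doering oxidation (activated DMSO, alkoxysulfonium ylide) can only oxidise the primary alcohol, since the tertiary one has no carbinol hydrogen, and the quaternary alpha carbon cannot epimerise.

Step 5
Reactants: 7 (2S)-2-hydroxy-2-[(1R)-4-methylcyclohex-3-en-1-yl]propanal; 8 allyl bromide
Product: 10 (2S,3S)-2-[(1R)-4-methylcyclohex-3-en-1-yl]hex-5-ene-2,3-diol, via allylindium dibromide 9 (not isolated)
Conditions: indium powder, THF–H2O (1:1), rt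
Reagents that add atoms: allyl bromide (reactant 8) C=CCBr; indium [In] (metal of 9)
Why: Barbier-type indium-mediated allylation in water under chelation control: trivalent indium should bind the free alpha-hydroxyl and the carbonyl oxygen in a five-membered chelate, and the allyl group should add to the aldehyde face flanked by the methyl group instead of the cyclohexenyl ring, which sets C3 as S.

Step 6
Reactants: 10 (2S,3S)-2-[(1R)-4-methylcyclohex-3-en-1-yl]hex-5-ene-2,3-diol; 11 2-methylbut-2-ene
Product: 12 (2S,3S)-6-methyl-2-[(1R)-4-methylcyclohex-3-en-1-yl]hept-5-ene-2,3-diol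
Conditions: second-generation Grubbs catalyst RuCl2(=CHPh)(PCy3)(H2IMes) (cat.), neat 2-methylbut-2-ene, rt
Reagents that add atoms: 2-methylbut-2-ene (reactant 11) CC=C(C)C
Why: Olefin cross-metathesis should exchange the methylene of the monosubstituted vinyl group for the isopropylidene unit of the excess 2-methylbut-2-ene, while the trisubstituted ring alkene does not engage the ruthenium carbene and no stereocentre is touched.

Step 7
Reactants: 12 (2S,3S)-6-methyl-2-[(1R)-4-methylcyclohex-3-en-1-yl]hept-5-ene-2,3-diol
Product: 13 (2S,3S)-2-hydroxy-6-methyl-2-[(1R)-4-methylcyclohex-3-en-1-yl]hept-5-en-3-yl acetate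
Conditions: Ac2O, pyridine, DMAP (cat.), CH2Cl2, 0 °C to rt
Reagents that add atoms: acetic anhydride CC(=O)OC(C)=O
Why: DMAP-catalysed acylation should take the secondary hydroxyl and leave the hindered tertiary one free, which installs the acetate of the target and removes the secondary oxygen as a competing nucleophile in the next step.

Step 8
Reactants: 13 (2S,3S)-2-hydroxy-6-methyl-2-[(1R)-4-methylcyclohex-3-en-1-yl]hept-5-en-3-yl acetate
Product: 14 (2S,3S,5S)-5-bromo-2,6,6-trimethyl-2-[(1R)-4-methylcyclohex-3-en-1-yl]oxan-3-yl acetate
Conditions: 2,4,4,6-tetrabromocyclohexa-2,5-dien-1-one (TBCO, 1.0 equiv), MeNO2, −20 to 0 °C, dark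
Reagents that add atoms: 2,4,4,6-tetrabromocyclohexa-2,5-dien-1-one O=C1C(Br)=CC(Br)(Br)C=C1Br
Why: Bromoetherification: TBCO should transfer Br+ to the prenyl alkene and the tertiary hydroxyl should open the bromonium at the more substituted carbon C6 (6-endo, Markovnikov) through a chair in which the cyclohexenyl group on C2 is equatorial, the C2 methyl and the C3 acetate are axial and the anti-delivered bromine is equatorial, which sets C5 as S.

Step 9
Reactants: 14 (2S,3S,5S)-5-bromo-2,6,6-trimethyl-2-[(1R)-4-methylcyclohex-3-en-1-yl]oxan-3-yl acetate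
Product: 15 (2S,3S,5S)-5-bromo-2-[(1R,3S,4S)-3-chloro-4-hydroxy-4-methylcyclohexyl]-2,6,6-trimethyloxan-3-yl acetate
Conditions: N-chlorosuccinimide, acetone–H2O, 0 °C to rt
Reagents that add atoms: N-chlorosuccinimide O=C1CCC(=O)N1Cl; water O
Why: Halohydrin formation: water should open the chloronium ion at the tertiary carbon C4' (Markovnikov) in the trans-diaxial, chair-like mode (Fürst–Plattner rule), which is open only to the chloronium on the face trans to the equatorial oxane at C1', so that Cl becomes axial at C3' (S) and OH axial at C4' (S).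

Step 10
Reactants: 15 (2S,3S,5S)-5-bromo-2-[(1R,3S,4S)-3-chloro-4-hydroxy-4-methylcyclohexyl]-2,6,6-trimethyloxan-3-yl acetate
Product: 16 (2S,3S,5S)-5-bromo-2-[(1R,3S,4S)-4-bromo-3-chloro-4-methylcyclohexyl]-2,6,6-trimethyloxan-3-yl acetate
Conditions: Me3SiBr (1.5 equiv), CH2Cl2, 0 °C
Reagents that add atoms: bromotrimethylsilane C[Si](C)(C)Br
Why: SN1-type substitution of a tertiary alcohol by Me3SiBr with neighbouring-group participation: the axial C3'–Cl is antiperiplanar to the departing silyloxonium, so the cation should be chlorine-bridged or shielded on that face and bromide should enter C4' axially and anti to chlorine, giving the trans-diaxial dihalide with net retention at C4' (S), while the acetate, the secondary bromide and the hindered ring ether should survive a small excess of reagent at 0 °C.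

Step 11
Reactants: 16 (2S,3S,5S)-5-bromo-2-[(1R,3S,4S)-4-bromo-3-chloro-4-methylcyclohexyl]-2,6,6-trimethyloxan-3-yl acetate
Product: 17 acetylcaespitol [(2S,3S,5S)-5-bromo-2-[(1R,3R,4R)-3-bromo-4-chloro-4-methylcyclohexyl]-2,6,6-trimethyloxan-3-yl acetate]
Conditions: MeNO2, solid NaHCO3, 60 °C, dark
Reagents that add atoms: none
Why: On heating, the antiperiplanar axial C4'–Br and C3'–Cl bonds of 16 should exchange places in one concerted suprafacial double 1,2-shift through a doubly halogen-bridged transition state (dyotropic rearrangement of the first type); the closest known reaction is the thermal diaxial-to-diequatorial rearrangement of steroidal and terpenoid vicinal bromochlorides, in which the two halogens interchange. No ring is closed: only the C4'–Br and C3'–Cl bonds break and the C4'–Cl and C3'–Br bonds form, each halogen staying on its own face of ring B. Both carbons are therefore inverted stereospecifically, C3' from S to R (Br equatorial and cis to the oxane at C1') and C4' from S to R (Cl equatorial, methyl axial), the controlling element being the fixed anti relationship of the two migrating bonds. The step needs the concerted interchange to be faster than ionisation or loss of HBr at the tertiary bromide, and it needs the equilibrium to lie on the diequatorial side. The bulky equatorial oxane at C1' locks ring B in the chair that holds both halogens axial and antiperiplanar, the geometry the bridged transition state demands, while the polar non-nucleophilic solvent and solid NaHCO3 should suppress solvolysis and acid-catalysed elimination. Exchange of a tertiary C–Br/secondary C–Cl pair for a tertiary C–Cl/secondary C–Br pair and better solvation of the more polar diequatorial dihalide should favour 17 (against the cost of an axial methyl, so the driving force is small), and unchanged 16 can be resubmitted.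

**Compound list**

1 | (R)-(+)-limonene | C=C(C)[C@@H]1CCC(C)=CC1 | starting material
2 | 10-lithiolimonene, [2-[(1R)-4-methylcyclohex-3-en-1-yl]prop-2-en-1-yl]lithium | [Li]CC(=C)[C@@H]1CCC(C)=CC1 | intermediate
3 | dimethyl [2-[(1R)-4-methylcyclohex-3-en-1-yl]prop-2-en-1-yl]boronate | COB(OC)CC(=C)[C@@H]1CCC(C)=CC1 | intermediate
4 | (R)-limonen-10-ol, 2-[(1R)-4-methylcyclohex-3-en-1-yl]prop-2-en-1-ol | C=C(CO)[C@@H]1CCC(C)=CC1 | intermediate
5 | [(2S)-2-[(1R)-4-methylcyclohex-3-en-1-yl]oxiran-2-yl]methanol | OC[C@]2(CO2)[C@@H]1CCC(C)=CC1 | intermediate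
6 | (2S)-2-[(1R)-4-methylcyclohex-3-en-1-yl]propane-1,2-diol | OC[C@](O)(C)[C@@H]1CCC(C)=CC1 | intermediate
7 | (2S)-2-hydroxy-2-[(1R)-4-methylcyclohex-3-en-1-yl]propanal | O=C[C@](O)(C)[C@@H]1CCC(C)=CC1 | intermediate
8 | allyl bromide | C=CCBr | starting material
9 | allylindium dibromide (trivalent indium) | C=CC[In](Br)Br | intermediate
10 | (2S,3S)-2-[(1R)-4-methylcyclohex-3-en-1-yl]hex-5-ene-2,3-diol | C=CC[C@H](O)[C@](O)(C)[C@@H]1CCC(C)=CC1 | intermediate
11 | 2-methylbut-2-ene | CC=C(C)C | starting material
12 | (2S,3S)-6-methyl-2-[(1R)-4-methylcyclohex-3-en-1-yl]hept-5-ene-2,3-diol | CC(C)=CC[C@H](O)[C@](O)(C)[C@@H]1CCC(C)=CC1 | intermediate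
13 | (2S,3S)-2-hydroxy-6-methyl-2-[(1R)-4-methylcyclohex-3-en-1-yl]hept-5-en-3-yl acetate | CC(C)=CC[C@H](OC(C)=O)[C@](O)(C)[C@@H]1CCC(C)=CC1 | intermediate
14 | (2S,3S,5S)-5-bromo-2,6,6-trimethyl-2-[(1R)-4-methylcyclohex-3-en-1-yl]oxan-3-yl acetate | CC(=O)O[C@H]1C[C@H](Br)C(C)(C)O[C@@]1(C)[C@@H]1CCC(C)=CC1 | intermediate
15 | (2S,3S,5S)-5-bromo-2-[(1R,3S,4S)-3-chloro-4-hydroxy-4-methylcyclohexyl]-2,6,6-trimethyloxan-3-yl acetate | CC(=O)O[C@H]1C[C@H](Br)C(C)(C)O[C@@]1(C)[C@@H]1CC[C@](C)(O)[C@@H](Cl)C1 | intermediate
16 | (2S,3S,5S)-5-bromo-2-[(1R,3S,4S)-4-bromo-3-chloro-4-methylcyclohexyl]-2,6,6-trimethyloxan-3-yl acetate | CC(=O)O[C@H]1C[C@H](Br)C(C)(C)O[C@@]1(C)[C@@H]1CC[C@](C)(Br)[C@@H](Cl)C1 | intermediate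
17 | acetylcaespitol, (2S,3S,5S)-5-bromo-2-[(1R,3R,4R)-3-bromo-4-chloro-4-methylcyclohexyl]-2,6,6-trimethyloxan-3-yl acetate | CC(=O)O[C@H]1C[C@H](Br)C(C)(C)O[C@@]1(C)[C@@H]1CC[C@@](C)(Cl)[C@H](Br)C1 | target

**Count and risks**

Total step count: 11. Longest linear sequence: 11 steps, from (R)-limonene 1 to 17.

Steps most likely to fail:

Step 11. The diaxial/diequatorial equilibrium may settle on the wrong side, or ionisation of the tertiary bromide with loss of HBr may outrun the concerted shift. The fallback sets out from alkene 14 and comes back at 17. It adds bromine monochloride directly, from Bu4NBrCl2 in CH2Cl2 at low temperature, a Markovnikov anti-addition that puts Cl on C4' and Br on C3'. The bromonium on the face cis to the oxane, opened at C4' in the non-chair mode, would give 17 itself. The faster diaxial opening of the other bromonium would give (2S,3S,5S)-5-bromo-2-[(1R,3S,4S)-3-bromo-4-chloro-4-methylcyclohexyl]-2,6,6-trimethyloxan-3-yl acetate F1. Compound 17 is therefore expected as the minor adduct, to be separated by chromatography, and this fallback gives up stereocontrol in exchange for a constitution that is certain.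

Step 8. The bromonium source may attack the ring B alkene, with cineole-type closure by the same tertiary hydroxyl; the prenyl bromonium may open 5-exo instead of 6-endo; or the facial selectivity of the cyclisation may be poor. The fallback sets out from diol 10 and comes back at chlorohydrin 15. It reorders the halogenations so that each electrophile meets only one reactive alkene:
- Acetylation of 10 (Ac2O, pyridine, DMAP) would give (2S,3S)-2-hydroxy-2-[(1R)-4-methylcyclohex-3-en-1-yl]hex-5-en-3-yl acetate F2.
- N-Chlorosuccinimide in aqueous acetone should react at the trisubstituted ring alkene much faster than at the monosubstituted vinyl group, giving (2S,3S)-2-[(1R,3S,4S)-3-chloro-4-hydroxy-4-methylcyclohexyl]-2-hydroxyhex-5-en-3-yl acetate F3.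
- Cross-metathesis with 2-methylbut-2-ene and the second-generation Grubbs catalyst RuCl2(=CHPh)(PCy3)(H2IMes) would give (2S,3S)-2-[(1R,3S,4S)-3-chloro-4-hydroxy-4-methylcyclohexyl]-2-hydroxy-6-methylhept-5-en-3-yl acetate F4.
- TBCO bromoetherification of F4, which now has a single alkene and a remote second tertiary hydroxyl, would deliver 15.

Step 10. The tertiary cation may lose its stereochemical integrity or eliminate, or bromide may attack the chlorine of the bridged ion and regenerate the alkene. The fallback sets out from alkene 14 and comes back at 16. It avoids the alcohol altogether. Ene-type allylic chlorination with transposition of the double bond (Ca(OCl)2 and solid CO2 in CH2Cl2–H2O) would give (2S,3S,5S)-5-bromo-2-[(1R,3S)-3-chloro-4-methylidenecyclohexyl]-2,6,6-trimethyloxan-3-yl acetate F5, the axial C3' epimer being separated if both faces react. Markovnikov hydrobromination of the exocyclic methylene (HBr, CH2Cl2, −78 °C) should then place bromide on C4' axially, anti to the axial chlorine, giving 16.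

Further compounds
F1 | step 11 | (2S,3S,5S)-5-bromo-2-[(1R,3S,4S)-3-bromo-4-chloro-4-methylcyclohexyl]-2,6,6-trimethyloxan-3-yl acetate | CC(=O)O[C@H]1C[C@H](Br)C(C)(C)O[C@@]1(C)[C@@H]1CC[C@](C)(Cl)[C@@H](Br)C1
F2 | step 8 | (2S,3S)-2-hydroxy-2-[(1R)-4-methylcyclohex-3-en-1-yl]hex-5-en-3-yl acetate | C=CC[C@H](OC(C)=O)[C@](O)(C)[C@@H]1CCC(C)=CC1
F3 | step 8 | (2S,3S)-2-[(1R,3S,4S)-3-chloro-4-hydroxy-4-methylcyclohexyl]-2-hydroxyhex-5-en-3-yl acetate | C=CC[C@H](OC(C)=O)[C@](O)(C)[C@@H]1CC[C@](C)(O)[C@@H](Cl)C1
F4 | step 8 | (2S,3S)-2-[(1R,3S,4S)-3-chloro-4-hydroxy-4-methylcyclohexyl]-2-hydroxy-6-methylhept-5-en-3-yl acetate | CC(C)=CC[C@H](OC(C)=O)[C@](O)(C)[C@@H]1CC[C@](C)(O)[C@@H](Cl)C1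
F5 | step 10 | (2S,3S,5S)-5-bromo-2-[(1R,3S)-3-chloro-4-methylidenecyclohexyl]-2,6,6-trimethyloxan-3-yl acetate | CC(=O)O[C@H]1C[C@H](Br)C(C)(C)O[C@@]1(C)[C@@H]1CCC(=C)[C@@H](Cl)C1
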